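## Retrosynthetic overview

1. The target comes from the C2-symmetric bis(2-hydroxy-5-methoxy-6-methyl-1,4-benzoquinone) by hydrolysis of one of its two remote, equivalent vinylogous methyl esters.
2. That bis-quinone comes from 1,13-bis(3,5-dimethoxyphenyl)tridecane. Both ends are decorated at the same time: C-methylation between the OMe groups, dibromination, Br to OH, then oxidative demethylation.
3. Key disconnection: both benzylic C–C bonds of the tether (C1–C2 and C12–C13) are cut at once. This gives 2 × 3,5-dimethoxybenzaldehyde plus Br(CH2)11Br. The aldehyde carbon is reversed to a carbanion equivalent as its N–H hydrazone, N2 leaves, and CH2 is delivered directly.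
4. No ring is built. Both carbocycles are bought as the benzene ring of the aldehyde, and both become quinones together in step 5.

Assumption: the target has no stereocentre and no stereogenic double bond, so it is achiral and needs no stereocontrol. The tether is read from the SMILES as 13 CH2 groups.

## Route

Step 1
Reactants: 1 3,5-dimethoxybenzaldehyde (2.5 equiv); 2 hydrazine monohydrate; 3 1,11-dibromoundecane (1 equiv)
Product: 5 1,13-bis(3,5-dimethoxyphenyl)tridecane, via 3,5-dimethoxybenzaldehyde hydrazone 4 (not isolated)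
Conditions: (i) N2H4·H2O (1.1 equiv per CHO), THF, rt, 1 h, then 4 Å MS; (ii) 3, Ni(cod)2 (10 mol %), PMe3 (40 mol %), K3PO4 (3 equiv), THF, 70 °C, 24 h
Reagents that add atoms: none
Why: In the N–H hydrazone the former carbonyl carbon is the nucleophilic end of a diaza-allyl system, so Ni-catalysed cross-coupling with an unactivated primary alkyl bromide (Wolff–Kishner-type umpolung alkylation) joins two normally electrophilic carbons; the alkyl diazene then loses N2 to give CH2 directly, the ortho-unsubstituted aryl hydrazone is the favourable substrate class, both C–Br ends react independently, and no stereocentre forms.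

Step 2
Reactants: 5 1,13-bis(3,5-dimethoxyphenyl)tridecane
Product: 7 1,13-bis(3,5-dimethoxy-4-methylphenyl)tridecane, via dilithio arene 6 (not isolated)
Conditions: n-BuLi (2.6 equiv), THF, 0 °C → rt, 2 h; MeI (4 equiv), 0 °C → rt
Reagents that add atoms: iodomethane, CI (n-butyllithium, [Li]CCCC, supplies the Li of intermediate 6 only)
Why: Directed ortho-metalation of a 5-alkylresorcinol dimethyl ether takes only the C–H flanked by both OMe groups, and the aryllithium is methylated by SN2 on MeI.

Step 3
Reactants: 7 1,13-bis(3,5-dimethoxy-4-methylphenyl)tridecane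
Product: 8 1,13-bis(2,6-dibromo-3,5-dimethoxy-4-methylphenyl)tridecane
Conditions: NBS (4.4 equiv), CH2Cl2–MeCN 1:1, 0 °C → rt, dark
Reagents that add atoms: N-bromosuccinimide, O=C1CCC(=O)N1Br
Why: In this electrophilic aromatic bromination the only two free positions of each ring are each ortho to one OMe and para to the other, and the polar medium in the dark suppresses benzylic radical bromination.

Step 4
Reactants: 8 1,13-bis(2,6-dibromo-3,5-dimethoxy-4-methylphenyl)tridecane
Product: 11 2,2'-(tridecane-1,13-diyl)bis(4,6-dimethoxy-5-methylbenzene-1,3-diol), via tetralithio arene 9 (not isolated), via tetrakis(dimethoxyboryl) arene 10 (not isolated)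
Conditions: t-BuLi (8.8 equiv), THF, −78 °C, 1 h; B(OMe)3 (8 equiv), −78 °C → rt; AcOH, then 30 % H2O2, 0 °C → rt, Ar; product used promptly
Reagents that add atoms: hydrogen peroxide, OO (for the intermediates only: tert-butyllithium, [Li]C(C)(C)C; trimethyl borate, COB(OC)OC)
Why: Br/Li exchange is irreversible with two t-BuLi per bromide, each aryllithium is stabilised by its ortho OMe group, and borate trapping followed by peroxide-induced 1,2-aryl migration (boronate oxidation) puts an OH exactly where each Br stood.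

Step 5
Reactants: 11 2,2'-(tridecane-1,13-diyl)bis(4,6-dimethoxy-5-methylbenzene-1,3-diol)
Product: 12 3,3'-(tridecane-1,13-diyl)bis(2-hydroxy-5-methoxy-6-methyl-1,4-benzoquinone)
Conditions: PhI(OAc)2 (2.2 equiv), MeCN–THF–H2O, 0 °C, 30 min
Reagents that add atoms: water, O
Why: In this hypervalent-iodine oxidative demethylation of a p-methoxyphenol, water adds to the OMe-bearing para carbon and the hemiketal loses MeOH; the two OH/OMe pairs of each ring are mirror-related, even an ortho attack tautomerises to the same hydroxy-p-quinone, and the fully substituted product cannot react further.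

Step 6
Reactants: 12 3,3'-(tridecane-1,13-diyl)bis(2-hydroxy-5-methoxy-6-methyl-1,4-benzoquinone)
Product: 13 2,5-dihydroxy-3-[13-(2-hydroxy-5-methoxy-6-methyl-1,4-benzoquinon-3-yl)tridecyl]-6-methyl-1,4-benzoquinone (target, achiral)
Conditions: 1 M aq NaOH (10 equiv), dioxane, 75 °C, N2, stopped at about 50 % OMe conversion (HPLC); 1 M HCl; oxalic-acid-treated SiO2 or RP-HPLC; recovered 12 recycled
Reagents that add atoms: sodium hydroxide, [Na+].[OH-]
Why: Hydroxide adds to the OMe-bearing carbon of the vinylogous ester and expels methoxide (addition–elimination, vinylogous saponification); the rings are insulated by 13 CH2 groups and react independently, so half conversion gives a 1:2:1 mixture with 13 as the main component (at most 50 % per pass), and the alcohol-free solvent prevents ether exchange.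

## Compound list

1 | 3,5-dimethoxybenzaldehyde | COc1cc(C=O)cc(OC)c1 | starting material
2 | hydrazine monohydrate | NN.O | starting material
3 | 1,11-dibromoundecane | BrCCCCCCCCCCCBr | starting material
4 | (E)-3,5-dimethoxybenzaldehyde hydrazone | COc1cc(/C=N/N)cc(OC)c1 | intermediate
5 | 1,13-bis(3,5-dimethoxyphenyl)tridecane | COc1cc(CCCCCCCCCCCCCc2cc(OC)cc(OC)c2)cc(OC)c1 | intermediate
6 | 1,13-bis(4-lithio-3,5-dimethoxyphenyl)tridecane | COc1cc(CCCCCCCCCCCCCc2cc(OC)c([Li])c(OC)c2)cc(OC)c1[Li] | intermediate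
7 | 1,13-bis(3,5-dimethoxy-4-methylphenyl)tridecane | COc1cc(CCCCCCCCCCCCCc2cc(OC)c(C)c(OC)c2)cc(OC)c1C | intermediate
8 | 1,13-bis(2,6-dibromo-3,5-dimethoxy-4-methylphenyl)tridecane | COc1c(C)c(OC)c(Br)c(CCCCCCCCCCCCCc2c(Br)c(OC)c(C)c(OC)c2Br)c1Br | intermediate
9 | 1,13-bis(2,6-dilithio-3,5-dimethoxy-4-methylphenyl)tridecane | COc1c(C)c(OC)c([Li])c(CCCCCCCCCCCCCc2c([Li])c(OC)c(C)c(OC)c2[Li])c1[Li] | intermediate
10 | 1,13-bis[2,6-bis(dimethoxyboryl)-3,5-dimethoxy-4-methylphenyl]tridecane | COc1c(C)c(OC)c(B(OC)OC)c(CCCCCCCCCCCCCc2c(B(OC)OC)c(OC)c(C)c(OC)c2B(OC)OC)c1B(OC)OC | intermediate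
11 | 2,2'-(tridecane-1,13-diyl)bis(4,6-dimethoxy-5-methylbenzene-1,3-diol) | COc1c(C)c(OC)c(O)c(CCCCCCCCCCCCCc2c(O)c(OC)c(C)c(OC)c2O)c1O | intermediate
12 | 3,3'-(tridecane-1,13-diyl)bis(2-hydroxy-5-methoxy-6-methyl-1,4-benzoquinone) | COC1=C(C)C(=O)C(O)=C(CCCCCCCCCCCCCC2=C(O)C(=O)C(C)=C(OC)C2=O)C1=O | intermediate
13 | 2,5-dihydroxy-3-[13-(2-hydroxy-5-methoxy-6-methyl-1,4-benzoquinon-3-yl)tridecyl]-6-methyl-1,4-benzoquinone | COC1=C(C)C(=O)C(O)=C(CCCCCCCCCCCCCC2=C(O)C(=O)C(C)=C(O)C2=O)C1=O | target

## Step count and risks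

Total steps: 6. Longest linear sequence: 6.

**Step 1.** The double Ni-catalysed hydrazone alkylation can lose material to N-alkylation, to β-hydride elimination, or by stopping at the mono-coupled bromide.
- The fallback sets out from 1 and comes back at 5.
- 1 is treated with propane-1,3-dithiol and BF3·OEt2 (CH2Cl2, 0 °C) to give 2-(3,5-dimethoxyphenyl)-1,3-dithiane F1.
- n-BuLi (THF, −30 °C) makes the 2-lithiodithiane, a stoichiometric acyl anion equivalent. It is alkylated at both ends of 3 (0.45 equiv) to give 1,11-bis[2-(3,5-dimethoxyphenyl)-1,3-dithian-2-yl]undecane F2.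
- Raney nickel (EtOH, reflux) removes the sulfur and gives 5.
- This costs two more steps.

**Step 4.** The fourfold Br/Li exchange and borylation can be incomplete, giving protonated or protodeboronated rings.
- The fallback sets out from 7 and comes back at 12, and uses no organometallic reagent.
- 7 is oxidised with 30 % H2O2 in HCO2H (rt). The only free ring positions are para to an OMe group, and the phenol formed is oxidised further with loss of methanol. The product is 6,6'-(tridecane-1,13-diyl)bis(2-methoxy-3-methyl-1,4-benzoquinone) F3.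
- Nucleophilic epoxidation (H2O2, Na2CO3, aq dioxane, 0 °C) takes the electron-poor CH=C(alkyl) bond and not the methoxy-substituted one. It gives 1,1'-(tridecane-1,13-diyl)bis(3-methoxy-4-methyl-7-oxabicyclo[4.1.0]hept-3-ene-2,5-dione) F4 as a diastereomer mixture, which does not matter because these centres are destroyed next.
- Conc. H2SO4 (0 °C), then water, isomerises each epoxy-dione to the hydroxyquinone, which is 12.

**Step 6.** The yield is capped at 50 % per pass, the separation may be difficult, and the quinones are exposed to hot alkali.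
- The fallback sets out from 3 and 4 and comes back at 13. It differentiates the two rings from the start.
- 4 is coupled under the step 1 conditions with 5 equiv of 3 (excess recovered) to give 1-(12-bromododecyl)-3,5-dimethoxybenzene F5.
- Commercial 3,5-dihydroxybenzaldehyde with MOMCl and iPr2NEt gives 3,5-bis(methoxymethoxy)benzaldehyde F6.
- Hydrazine converts F6 into 3,5-bis(methoxymethoxy)benzaldehyde hydrazone F7. The same Ni coupling with F5 gives 1-[3,5-bis(methoxymethoxy)phenyl]-13-(3,5-dimethoxyphenyl)tridecane F8.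
- The conditions of steps 2 to 5 are then applied in turn:
  - step 2 conditions give 1-[3,5-bis(methoxymethoxy)-4-methylphenyl]-13-(3,5-dimethoxy-4-methylphenyl)tridecane F9;
  - step 3 conditions (with added NaHCO3) give the corresponding 2,6,2',6'-tetrabromide F10;
  - step 4 conditions give the corresponding tetraphenol F11;
  - step 5 conditions give the bis-quinone that carries OMe on one ring and OCH2OMe on the other, F12.
- 1 M HCl in THF (rt) cleaves only the very labile vinylogous MOM ester and gives 13 without any statistical event.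

## Further compounds

F1 | step 1 | 2-(3,5-dimethoxyphenyl)-1,3-dithiane | COc1cc(cc(OC)c1)C1SCCCS1
F2 | step 1 | 1,11-bis[2-(3,5-dimethoxyphenyl)-1,3-dithian-2-yl]undecane | COc1cc(cc(OC)c1)C1(CCCCCCCCCCCC2(SCCCS2)c2cc(OC)cc(OC)c2)SCCCS1
F3 | step 4 | 6,6'-(tridecane-1,13-diyl)bis(2-methoxy-3-methyl-1,4-benzoquinone) | COC1=C(C)C(=O)C=C(CCCCCCCCCCCCCC2=CC(=O)C(C)=C(OC)C2=O)C1=O
F4 | step 4 | 1,1'-(tridecane-1,13-diyl)bis(3-methoxy-4-methyl-7-oxabicyclo[4.1.0]hept-3-ene-2,5-dione), diastereomer mixture | COC1=C(C)C(=O)C2OC2(CCCCCCCCCCCCCC34OC3C(=O)C(C)=C(OC)C4=O)C1=O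
F5 | step 6 | 1-(12-bromododecyl)-3,5-dimethoxybenzene | COc1cc(CCCCCCCCCCCCBr)cc(OC)c1
F6 | step 6 | 3,5-bis(methoxymethoxy)benzaldehyde | COCOc1cc(C=O)cc(OCOC)c1
F7 | step 6 | (E)-3,5-bis(methoxymethoxy)benzaldehyde hydrazone | COCOc1cc(/C=N/N)cc(OCOC)c1
F8 | step 6 | 1-[3,5-bis(methoxymethoxy)phenyl]-13-(3,5-dimethoxyphenyl)tridecane | COCOc1cc(CCCCCCCCCCCCCc2cc(OC)cc(OC)c2)cc(OCOC)c1
F9 | step 6 | 1-[3,5-bis(methoxymethoxy)-4-methylphenyl]-13-(3,5-dimethoxy-4-methylphenyl)tridecane | COCOc1cc(CCCCCCCCCCCCCc2cc(OC)c(C)c(OC)c2)cc(OCOC)c1C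
F10 | step 6 | 1-[2,6-dibromo-3,5-bis(methoxymethoxy)-4-methylphenyl]-13-(2,6-dibromo-3,5-dimethoxy-4-methylphenyl)tridecane | COCOc1c(C)c(OCOC)c(Br)c(CCCCCCCCCCCCCc2c(Br)c(OC)c(C)c(OC)c2Br)c1Br
F11 | step 6 | 2-{13-[2,6-dihydroxy-3,5-bis(methoxymethoxy)-4-methylphenyl]tridecyl}-4,6-dimethoxy-5-methylbenzene-1,3-diol | COCOc1c(C)c(OCOC)c(O)c(CCCCCCCCCCCCCc2c(O)c(OC)c(C)c(OC)c2O)c1O
F12 | step 6 | 2-hydroxy-3-{13-[2-hydroxy-5-(methoxymethoxy)-6-methyl-1,4-benzoquinon-3-yl]tridecyl}-5-methoxy-6-methyl-1,4-benzoquinone | COCOC1=C(C)C(=O)C(O)=C(CCCCCCCCCCCCCC2=C(O)C(=O)C(C)=C(OC)C2=O)C1=O
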